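**Retrosynthetic overview**
Feature: the only ring to build is the central benzene ring, a resorcinol core with O at C1 and C3, H at C2, identical 4-hydroxybenzyl arms at C4 and C6 and the 2-phenylethyl chain at C5. Without the O-methyl group it has a mirror plane through C2 and C5.
Late disconnections: the two O-benzyl groups (hydrogenolysis), the C1 O-methyl group (methylation of either equivalent hydroxyl), and a sacrificial tert-butyl carboxylate on C6 that leaves as CO2 on aromatisation.
Key disconnection: C5–C6 and C2–C3. This splits the ring into C2–C1–C6 (an α-benzylated tert-butyl acetoacetate) and C3–C4–C5 (an α-benzylated 2,3-dienoate: ester carbon C3, α-carbon C4, central allene carbon C5, with the chain latent as =CH–CH2Ph).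
Both halves draw on one benzylic chloride: enolate alkylation gives the keto ester, and ylide alkylation followed by a ketene Wittig reaction gives the allenoate.
Ring order: the three outer benzene rings are bought. The central ring is the only one formed; it closes in step 4 and becomes aromatic in step 5.
Key step: step 4

Remark: the target has no stereocentre, axis or stereogenic double bond, so it is achiral and there is no enantiomer to select. The stereogenic elements of 3, 5, 9, 10, 11, 12 and 13 are racemic or undefined, and all are erased by step 5.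

Step 1
Reactants: 1 tert-butyl acetoacetate; 2 4-(benzyloxy)benzyl chloride
Product: 3 tert-butyl 2-[4-(benzyloxy)benzyl]-3-oxobutanoate (racemic)
Conditions: 1 (1.3 equiv), NaH (1.2 equiv), THF, 0 °C; then 2 (1.0 equiv), DMF co-solvent, 0 → 50 °C
Reagents that add atoms: none
Why: Acetoacetic ester C-alkylation (SN2 of the sodium enolate on an activated benzylic chloride), in which the excess of 1 suppresses dialkylation and the new stereocentre is racemic and labile, which does not matter.

Step 2
Reactants: 4 methyl (triphenylphosphoranylidene)acetate; 2 4-(benzyloxy)benzyl chloride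
Product: 5 {3-[4-(benzyloxy)phenyl]-1-methoxy-1-oxopropan-2-yl}triphenylphosphonium chloride (racemic)
Conditions: 2 (1.1 equiv), CHCl3, reflux; precipitation with Et2O
Reagents that add atoms: none
Why: C-alkylation of a stabilised phosphonium ylide by a reactive p-alkoxybenzyl chloride, the standard entry to α-substituted ylide salts, with the slight excess of 2 consuming any ylide freed by transylidation.

Step 3
Reactants: 5 {3-[4-(benzyloxy)phenyl]-1-methoxy-1-oxopropan-2-yl}triphenylphosphonium chloride; 6 3-phenylpropanoyl chloride
Product: 9 methyl 2-[4-(benzyloxy)benzyl]-5-phenylpenta-2,3-dienoate (racemic allene axis), via ylide 7 (not isolated), via benzylketene 8 (not isolated)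
Conditions: Et3N (2.2 equiv), CH2Cl2, 0 °C; 6 (1.1 equiv) added slowly, 0 °C → rt; Ph3PO removed by trituration, short silica column
Reagents that add atoms: none
Why: Ketene Wittig allenoate synthesis, in which one equivalent of amine frees ylide 7, the second dehydrochlorinates 6 to ketene 8, and olefination of the ketene C=O gives the 2,4-disubstituted allenoate whose racemic axis is erased in step 4.

Step 4
Reactants: 3 tert-butyl 2-[4-(benzyloxy)benzyl]-3-oxobutanoate; 9 methyl 2-[4-(benzyloxy)benzyl]-5-phenylpenta-2,3-dienoate
Product: 12 tert-butyl 1,3-bis[4-(benzyloxy)benzyl]-4,6-dioxo-2-(2-phenylethyl)cyclohex-2-ene-1-carboxylate (racemic), via kinetic Michael adduct 10 (not isolated), via conjugated ester 11 (not isolated)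
Conditions: 3 (1.2 equiv), KOt-Bu (0.15 equiv), THF, 0 °C, slow addition of 9, → rt; then KOt-Bu (1.3 equiv), THF–t-BuOH, rt → 45 °C; cold 1 M HCl to pH 4
Reagents that add atoms: none
Why: Proposed new method: in the first stage the potassium enolate of 3, buffered by the excess of 3 so that nothing more basic meets the allenoate, adds through C6 (arene numbering) to the sp central carbon C5 of 9 from the side of the allenic hydrogen, and the dienolate is protonated kinetically at C4 to give the β,γ-unsaturated adduct 10. In the second stage full KOt-Bu regenerates the dienolate, whose protonation at the γ-carbon turns =CH–CH2Ph into the CH2CH2Ph chain (conjugated ester 11), and it enolises the methyl group C2, the only enolisable ketone position now that C6 is quaternary, which attacks the ester carbon C3 in a 6-(enolendo)-exo-trig Dieckmann closure of the one new ring, after which loss of methoxide and deprotonation of the 1,3-diketone pull the preceding equilibria forward. The closest known reaction types are the Michael addition of 1,3-dicarbonyl anions to the central carbon of 2,3-allenoates, the Michael–Claisen synthesis of cyclohexane-1,3-diones and the Michael–Dieckmann synthesis of resorcinols from acetonedicarboxylate anions and activated allenes or alkynes, and new here are the tertiary donor, the 2,4-disubstituted allenoate and the blocked quaternary carbon. Site selectivity in the ketone half comes from the tert-butyl ester, which makes C6 the only Michael donor and resists alkoxide, while the strain released from the allene makes downhill and hard to reverse an addition that would be expected to fail on the corresponding α,β-disubstituted acrylate, and it delivers the ring at the resorcinol oxidation level. The E and Z isomers of 11 interconvert through the dienolate so that the Z isomer (ester cis to C6) is drained by cyclisation, and any enol lactone from O-acylation is reopened by alkoxide whereas the C-acylated product is held as its stabilised enolate. The quaternary stereocentre at C6 forms as a racemate under no control, and none is needed because step 5 removes it.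

Step 5
Reactants: 12 tert-butyl 1,3-bis[4-(benzyloxy)benzyl]-4,6-dioxo-2-(2-phenylethyl)cyclohex-2-ene-1-carboxylate
Product: 14 4,6-bis[4-(benzyloxy)benzyl]-5-(2-phenylethyl)benzene-1,3-diol, via keto acid 13 (not isolated)
Conditions: TFA–CH2Cl2 1:4, 0 °C → rt, N2 purge; concentrate, toluene, 50 °C
Reagents that add atoms: none
Why: Acidolysis of the tert-butyl ester (loss of isobutene) gives β-keto acid 13, whose decarboxylation leaves a cyclohexadienone that is simply the keto tautomer of resorcinol 14, and aryl benzyl ethers tolerate brief exposure to dilute TFA at or below room temperature.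

Step 6
Reactants: 14 4,6-bis[4-(benzyloxy)benzyl]-5-(2-phenylethyl)benzene-1,3-diol
Product: 15 2,4-bis[4-(benzyloxy)benzyl]-5-methoxy-3-(2-phenylethyl)phenol
Conditions: MeI (1.0 equiv), K2CO3 (1.0 equiv), acetone, N2, rt → 40 °C; unreacted 14 recovered and recycled
Reagents that add atoms: iodomethane, CI
Why: Williamson ether synthesis in which the two hydroxyls of 14 are related by the mirror plane through C2 and C5 so that either gives 15, the arm phenols are masked as benzyl ethers, and over-methylation is limited by the stoichiometry.

Step 7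
Reactants: 15 2,4-bis[4-(benzyloxy)benzyl]-5-methoxy-3-(2-phenylethyl)phenol
Product: 16 2,4-bis(4-hydroxybenzyl)-5-methoxy-3-(2-phenylethyl)phenol (IN1158)
Conditions: H2 (1 atm), 10% Pd/C, EtOAc–MeOH, rt
Reagents that add atoms: none
Why: Catalytic hydrogenolysis of the two aryl benzyl ethers, under which the diarylmethane and bibenzyl C–C bonds, the aryl methyl ether and the arenes are inert.

**Compound list**
1 | tert-butyl acetoacetate | CC(=O)CC(=O)OC(C)(C)C | starting material
2 | 4-(benzyloxy)benzyl chloride | ClCc1ccc(OCc2ccccc2)cc1 | starting material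
3 | tert-butyl 2-[4-(benzyloxy)benzyl]-3-oxobutanoate (racemic, labile centre) | CC(=O)C(Cc1ccc(OCc2ccccc2)cc1)C(=O)OC(C)(C)C | intermediate
4 | methyl (triphenylphosphoranylidene)acetate | COC(=O)C=P(c1ccccc1)(c1ccccc1)c1ccccc1 | starting material
5 | {3-[4-(benzyloxy)phenyl]-1-methoxy-1-oxopropan-2-yl}triphenylphosphonium chloride (racemic) | COC(=O)C(Cc1ccc(OCc2ccccc2)cc1)[P+](c1ccccc1)(c1ccccc1)c1ccccc1.[Cl-] | intermediate
6 | 3-phenylpropanoyl chloride | O=C(Cl)CCc1ccccc1 | starting material
7 | methyl 3-[4-(benzyloxy)phenyl]-2-(triphenylphosphoranylidene)propanoate | COC(=O)C(Cc1ccc(OCc2ccccc2)cc1)=P(c1ccccc1)(c1ccccc1)c1ccccc1 | intermediate (not isolated)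
8 | benzylketene (3-phenylprop-1-en-1-one) | O=C=CCc1ccccc1 | intermediate (not isolated)
9 | methyl 2-[4-(benzyloxy)benzyl]-5-phenylpenta-2,3-dienoate (racemic axis) | COC(=O)C(Cc1ccc(OCc2ccccc2)cc1)=C=CCc1ccccc1 | intermediate
10 | 1-tert-butyl 5-methyl 2-acetyl-2,4-bis[4-(benzyloxy)benzyl]-3-(2-phenylethylidene)pentanedioate (racemic, mixture of diastereomers and alkene isomers) | COC(=O)C(Cc1ccc(OCc2ccccc2)cc1)C(=CCc1ccccc1)C(Cc1ccc(OCc2ccccc2)cc1)(C(C)=O)C(=O)OC(C)(C)C | intermediate (not isolated)
11 | 5-tert-butyl 1-methyl 4-acetyl-2,4-bis[4-(benzyloxy)benzyl]-3-(2-phenylethyl)pent-2-enedioate (racemic, E and Z interconverting, Z cyclises) | COC(=O)C(Cc1ccc(OCc2ccccc2)cc1)=C(CCc1ccccc1)C(Cc1ccc(OCc2ccccc2)cc1)(C(C)=O)C(=O)OC(C)(C)C | intermediate (not isolated)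
12 | tert-butyl 1,3-bis[4-(benzyloxy)benzyl]-4,6-dioxo-2-(2-phenylethyl)cyclohex-2-ene-1-carboxylate (racemic) | O=C1CC(=O)C(Cc2ccc(OCc3ccccc3)cc2)(C(=O)OC(C)(C)C)C(CCc2ccccc2)=C1Cc1ccc(OCc2ccccc2)cc1 | intermediate
13 | 1,3-bis[4-(benzyloxy)benzyl]-4,6-dioxo-2-(2-phenylethyl)cyclohex-2-ene-1-carboxylic acid (racemic) | O=C1CC(=O)C(Cc2ccc(OCc3ccccc3)cc2)(C(=O)O)C(CCc2ccccc2)=C1Cc1ccc(OCc2ccccc2)cc1 | intermediate (not isolated)
14 | 4,6-bis[4-(benzyloxy)benzyl]-5-(2-phenylethyl)benzene-1,3-diol | Oc1cc(O)c(Cc2ccc(OCc3ccccc3)cc2)c(CCc2ccccc2)c1Cc1ccc(OCc2ccccc2)cc1 | intermediate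
15 | 2,4-bis[4-(benzyloxy)benzyl]-5-methoxy-3-(2-phenylethyl)phenol | COc1cc(O)c(Cc2ccc(OCc3ccccc3)cc2)c(CCc2ccccc2)c1Cc1ccc(OCc2ccccc2)cc1 | intermediate
16 | 2,4-bis(4-hydroxybenzyl)-5-methoxy-3-(2-phenylethyl)phenol (IN1158, achiral) | COc1cc(O)c(Cc2ccc(O)cc2)c(CCc2ccccc2)c1Cc1ccc(O)cc1 | target

Total step count: 7
Longest linear sequence: 6 steps (4 → 5 → 9 → 12 → 14 → 15 → 16)

**Steps most likely to fail**

1. Step 4 (bears the label).
- What may go wrong: the hindered tertiary enolate may add too slowly. Three processes could then take over: prototropic isomerisation of the allenoate towards a conjugated dienoate, retro-Claisen loss of the acetyl group from the quaternary adduct, or stalling at the open-chain stage. Incomplete migration of the double bond into the ring would not matter, because step 5 aromatises any positional isomer.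
- Fallback (known chemistry; the central ring is bought instead of built): it sets out from 2 and comes back at 14. Purchased 5-(2-phenylethyl)benzene-1,3-diol F1 is protected with MOMCl and i-Pr2NEt as 1,3-bis(methoxymethoxy)-5-(2-phenylethyl)benzene F2. NBS (2 equiv, MeCN, 0 °C) brominates the two positions flanking the chain, each para to one oxygen and ortho to the other, to give 2,4-dibromo-1,5-bis(methoxymethoxy)-3-(2-phenylethyl)benzene F3. Zinc dust and LiCl in THF convert 2 into [4-(benzyloxy)benzyl]zinc chloride F4. A double Negishi coupling of F3 with F4 (Pd(OAc)2, SPhos, THF, 50 °C) gives 2,4-bis[4-(benzyloxy)benzyl]-1,5-bis(methoxymethoxy)-3-(2-phenylethyl)benzene F5. HCl in MeOH then removes both MOM groups and delivers 14.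

2. Step 6.
- What may go wrong: the first methylation hardly changes the reactivity of the second hydroxyl. A near-statistical spread with over-methylation and the need for recycling is therefore to be expected.
- Fallback: it sets out from 12 and comes back at 15, bypassing 14. The methyl group is placed while the ring is still a 1,3-diketone, which can take up only one. TMSCHN2 (toluene–MeOH, 0 °C) O-methylates the enol to two enol ethers. These are tert-butyl 1,3-bis[4-(benzyloxy)benzyl]-4-methoxy-6-oxo-2-(2-phenylethyl)cyclohexa-2,4-diene-1-carboxylate F6 and tert-butyl 1,5-bis[4-(benzyloxy)benzyl]-2-methoxy-4-oxo-6-(2-phenylethyl)cyclohexa-2,5-diene-1-carboxylate F7. The mixture is not separated. Anhydrous TFA in CH2Cl2 cleaves the tert-butyl ester, and direct or vinylogous decarboxylative aromatisation of either isomer gives the same 15.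

3. Step 3.
- What may go wrong: dimerisation of the ketene, a slow Wittig reaction of the hindered α-branched ylide, and amine-induced isomerisation of the allenoate on prolonged contact could erode the step.
- Fallback: it sets out from 2 and comes back at 9, making the allene by β-elimination instead of olefination. The sodium enolate of purchased methyl 3-oxo-5-phenylpentanoate F8 is alkylated with 2 (NaH, THF–DMF) to give methyl 2-[4-(benzyloxy)benzyl]-3-oxo-5-phenylpentanoate F9. LiHMDS and then Tf2O at −78 °C give methyl 2-[4-(benzyloxy)benzyl]-5-phenyl-3-(trifluoromethylsulfonyloxy)pent-2-enoate F10. A second equivalent of LiHMDS removes a γ-proton, and E1cB loss of triflate gives 9. The α-substituent rules out formation of a 2-alkynoate.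

**Further compounds**
F1 | step 4 | 5-(2-phenylethyl)benzene-1,3-diol (purchased) | Oc1cc(O)cc(CCc2ccccc2)c1
F2 | step 4 | 1,3-bis(methoxymethoxy)-5-(2-phenylethyl)benzene | COCOc1cc(OCOC)cc(CCc2ccccc2)c1
F3 | step 4 | 2,4-dibromo-1,5-bis(methoxymethoxy)-3-(2-phenylethyl)benzene | COCOc1cc(OCOC)c(Br)c(CCc2ccccc2)c1Br
F4 | step 4 | [4-(benzyloxy)benzyl]zinc chloride | Cl[Zn]Cc1ccc(OCc2ccccc2)cc1
F5 | step 4 | 2,4-bis[4-(benzyloxy)benzyl]-1,5-bis(methoxymethoxy)-3-(2-phenylethyl)benzene | COCOc1cc(OCOC)c(Cc2ccc(OCc3ccccc3)cc2)c(CCc2ccccc2)c1Cc1ccc(OCc2ccccc2)cc1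
F6 | step 6 | tert-butyl 1,3-bis[4-(benzyloxy)benzyl]-4-methoxy-6-oxo-2-(2-phenylethyl)cyclohexa-2,4-diene-1-carboxylate (racemic) | COC1=CC(=O)C(Cc2ccc(OCc3ccccc3)cc2)(C(=O)OC(C)(C)C)C(CCc2ccccc2)=C1Cc1ccc(OCc2ccccc2)cc1
F7 | step 6 | tert-butyl 1,5-bis[4-(benzyloxy)benzyl]-2-methoxy-4-oxo-6-(2-phenylethyl)cyclohexa-2,5-diene-1-carboxylate (racemic) | COC1=CC(=O)C(Cc2ccc(OCc3ccccc3)cc2)=C(CCc2ccccc2)C1(Cc1ccc(OCc2ccccc2)cc1)C(=O)OC(C)(C)C
F8 | step 3 | methyl 3-oxo-5-phenylpentanoate (purchased) | COC(=O)CC(=O)CCc1ccccc1
F9 | step 3 | methyl 2-[4-(benzyloxy)benzyl]-3-oxo-5-phenylpentanoate (racemic) | COC(=O)C(Cc1ccc(OCc2ccccc2)cc1)C(=O)CCc1ccccc1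
F10 | step 3 | methyl 2-[4-(benzyloxy)benzyl]-5-phenyl-3-(trifluoromethylsulfonyloxy)pent-2-enoate (alkene geometry not defined, both isomers eliminate) | COC(=O)C(Cc1ccc(OCc2ccccc2)cc1)=C(CCc1ccccc1)OS(=O)(=O)C(F)(F)F
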